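## Retrosynthetic overview

1. Target 9 ⇐ racemic flavanone 8: the C2 configuration is selected last by a Rh-catalysed transfer-hydrogenation kinetic resolution that reduces only the 2R ketone.
2. 8 ⇐ 2'-hydroxychalcone 7: intramolecular oxa-Michael addition closes the pyranone ring (O1–C2), the only ring formed in the route.
3. 7 ⇐ acetophenone 4 + 4-methoxybenzaldehyde 5: a Claisen–Schmidt aldol condensation makes the key C–C bond (C2–C3 of the flavanone) and joins the A- and B-ring fragments.
4. 4 ⇐ 3,4,5-trimethoxyphenol 1: ortho-acetylation, bromination of the last ring C–H, Cu-catalysed methoxylation.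
5. Ring order: rings A and B are bought intact; ring C is closed in step 5.

Assumption: BF3·OEt2, KOH, NaOAc, Et3N and the Cu and Rh species act only as promoters or catalysts and are counted as unchanged. The sense of the resolution in step 6 is predicted from the standard transfer-hydrogenation model, so the configuration of 9 is confirmed by CD (2S: positive Cotton effect near 330 nm, negative near 290 nm) and chiral HPLC.

## Route

Step 1
Reactants: 1 3,4,5-trimethoxyphenol
Product: 2 1-(2-hydroxy-4,5,6-trimethoxyphenyl)ethanone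
Conditions: AcOH, BF3·OEt2 (3 equiv), 90 °C, 2 h; aq. NaOAc work-up
Reagents that add atoms: acetic acid, CC(=O)O
Why: BF3-mediated Friedel–Crafts (Nencki-type) C-acylation occurs ortho to the phenol at one of the two equivalent free positions of symmetric 1, and the chelated ortho-hydroxy ketone resists a second acylation.

Step 2
Reactants: 2 1-(2-hydroxy-4,5,6-trimethoxyphenyl)ethanone
Product: 3 1-(3-bromo-2-hydroxy-4,5,6-trimethoxyphenyl)ethanone
Conditions: NBS (1.05 equiv), MeCN, 0 °C → rt, dark
Reagents that add atoms: N-bromosuccinimide, O=C1CCC(=O)N1Br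
Why: Electrophilic aromatic bromination at the single remaining ring C–H (ortho to OH, para to OMe) is much faster than α-bromination of the chelated ketone.

Step 3
Reactants: 3 1-(3-bromo-2-hydroxy-4,5,6-trimethoxyphenyl)ethanone
Product: 4 1-(2-hydroxy-3,4,5,6-tetramethoxyphenyl)ethanone
Conditions: NaOMe (28% in MeOH, 8 equiv), CuBr (0.3 equiv), DMF, 110 °C, N2; then cold 2 M HCl
Reagents that add atoms: sodium methoxide, C[O-].[Na+]
Why: Copper-catalysed Ullmann-type methoxylation replaces the aryl bromide by OMe while the substrate sits as its phenoxide, which keeps the ketone from enolising or condensing.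

Step 4
Reactants: 4 1-(2-hydroxy-3,4,5,6-tetramethoxyphenyl)ethanone, 5 4-methoxybenzaldehyde
Product: 7 (E)-1-(2-hydroxy-3,4,5,6-tetramethoxyphenyl)-3-(4-methoxyphenyl)prop-2-en-1-one, via racemic aldol adduct 6 (not isolated)
Conditions: 5 (1.2 equiv), KOH (50% aq., 6 equiv), EtOH, 0 °C → rt, 24–48 h; then 2 M HCl, 0 °C
Reagents that add atoms: none
Why: In this Claisen–Schmidt crossed aldol condensation only the methyl ketone can enolise and the aldehyde cannot, so a single aldol 6 forms and E1cB dehydration gives the conjugated (E)-enone, creating the key C–C bond between the two fragments.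

Step 5
Reactants: 7 (E)-1-(2-hydroxy-3,4,5,6-tetramethoxyphenyl)-3-(4-methoxyphenyl)prop-2-en-1-one
Product: 8 (±)-5,6,7,8-tetramethoxy-2-(4-methoxyphenyl)chroman-4-one
Conditions: NaOAc (5 equiv), EtOH/H2O 10:1, reflux, 24–48 h; recovered 7 recycled
Reagents that add atoms: none
Why: Intramolecular oxa-Michael addition of the phenol to the enone closes ring C, favoured because the 6'-OMe twists the aroyl group out of conjugation, and it creates C2 as a racemate.

Step 6
Reactants: 8 (±)-5,6,7,8-tetramethoxy-2-(4-methoxyphenyl)chroman-4-one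
Product: 9 (2S)-5,6,7,8-tetramethoxy-2-(4-methoxyphenyl)chroman-4-one
Conditions: [Cp*RhCl((R,R)-TsDPEN)] (1 mol %), HCO2H/Et3N 5:2 (1.5 equiv HCO2H), EtOAc, 25–40 °C, stopped at 52–55% conversion (chiral HPLC); SiO2, then recrystallisation from EtOH; no base in work-up
Reagents that add atoms: none
Why: In this Noyori–Ikariya asymmetric transfer hydrogenation run as a kinetic resolution, the (R,R)-catalyst forms 4R carbinols, which is matched only for the 2R ketone (giving the cis-2,4-diequatorial alcohol), so the 2S ketone is left unreduced in high ee and the C2 stereocentre of 9 is fixed by this selection.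

## Compound list

1 | 3,4,5-trimethoxyphenol | COc1cc(O)cc(OC)c1OC | starting material
2 | 1-(2-hydroxy-4,5,6-trimethoxyphenyl)ethanone (2'-hydroxy-4',5',6'-trimethoxyacetophenone) | CC(=O)c1c(O)cc(OC)c(OC)c1OC | intermediate
3 | 1-(3-bromo-2-hydroxy-4,5,6-trimethoxyphenyl)ethanone | CC(=O)c1c(O)c(Br)c(OC)c(OC)c1OC | intermediate
4 | 1-(2-hydroxy-3,4,5,6-tetramethoxyphenyl)ethanone | CC(=O)c1c(O)c(OC)c(OC)c(OC)c1OC | intermediate
5 | 4-methoxybenzaldehyde | COc1ccc(C=O)cc1 | starting material
6 | (±)-3-hydroxy-1-(2-hydroxy-3,4,5,6-tetramethoxyphenyl)-3-(4-methoxyphenyl)propan-1-one (aldol adduct, not isolated) | COc1ccc(C(O)CC(=O)c2c(O)c(OC)c(OC)c(OC)c2OC)cc1 | intermediate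
7 | (E)-1-(2-hydroxy-3,4,5,6-tetramethoxyphenyl)-3-(4-methoxyphenyl)prop-2-en-1-one | COc1ccc(/C=C/C(=O)c2c(O)c(OC)c(OC)c(OC)c2OC)cc1 | intermediate
8 | (±)-5,6,7,8-tetramethoxy-2-(4-methoxyphenyl)chroman-4-one | COc1ccc(C2CC(=O)c3c(OC)c(OC)c(OC)c(OC)c3O2)cc1 | intermediate
9 | (2S)-5,6,7,8-tetramethoxy-2-(4-methoxyphenyl)chroman-4-one, (2S)-5,6,7,8,4'-pentamethoxyflavanone | COc1ccc([C@@H]2CC(=O)c3c(OC)c(OC)c(OC)c(OC)c3O2)cc1 | target

## Summary

Total step count: 6. Longest linear sequence: 6 steps (1 → 2 → 3 → 4 → 7 → 8 → 9). The resolution caps the last step at 50% yield.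

Three steps most likely to fail:

**Step 6 (kinetic resolution).** The C4 ketone is flanked by the 5-OMe group, so reduction may be slow or the selectivity factor too low. The fallback sets out from 4 and comes back at 9, creating the stereocentre by catalysis instead of selecting it. Crossed Claisen C-acylation of the lithium dianion of 4 (LiHMDS 3.2 equiv, THF, −78 °C, then Boc2O) gives tert-butyl 3-(2-hydroxy-3,4,5,6-tetramethoxyphenyl)-3-oxopropanoate F1. Knoevenagel condensation of this with 5 (piperidine/AcOH cat., 4 Å MS, toluene, rt) gives tert-butyl 2-(2-hydroxy-3,4,5,6-tetramethoxybenzoyl)-3-(4-methoxyphenyl)prop-2-enoate F2. A cinchona 9-epi-amino 3,5-bis(trifluoromethyl)phenyl thiourea (10 mol %, toluene, −25 °C) then catalyses an enantioselective oxa-Michael closure. I have not fixed which pseudo-enantiomer (quinine- or quinidine-derived) gives 2S; it is chosen by CD of the product. The closure gives tert-butyl (2S)-5,6,7,8-tetramethoxy-2-(4-methoxyphenyl)-4-oxochromane-3-carboxylate F3. TsOH in toluene at 80 °C in the same pot removes the ester group to give 9, which is recrystallised to raise the ee.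

**Step 3 (Ullmann methoxylation).** Protodebromination back to 2 or incomplete conversion is possible. The fallback sets out from 2 and comes back at 4, installing the oxygen by formylation and oxidation instead of halogen exchange. Duff formylation (hexamethylenetetramine, TFA, 85 °C, then aq. HCl) at the only free ring position gives 3-acetyl-2-hydroxy-4,5,6-trimethoxybenzaldehyde F4. Dakin oxidation of the ortho-hydroxy aldehyde (H2O2 1.1 equiv, aq. NaOH, 0 °C, N2, immediate acidification) gives 1-(2,3-dihydroxy-4,5,6-trimethoxyphenyl)ethanone F5. Selective methylation of the non-chelated 3-OH (MeI 1.05 equiv, Li2CO3, DMF, rt) gives 4.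

**Step 5 (oxa-Michael cyclisation).** The chalcone–flavanone equilibrium may stop short and leave a mixture that is tedious to separate. The fallback sets out from 4 and comes back at 8, closing the ring by irreversible O-alkylation instead of conjugate addition. Directed aldol addition of the dianion of 4 (LDA 2.2 equiv, THF, −78 °C) to 5 with an AcOH quench at −78 °C gives aldol 6, this time isolated. Mitsunobu cyclisation (PPh3, DIAD, THF, 0 °C → rt) gives 8; partial ionisation at the benzylic carbon does not matter because 8 is wanted as the racemate. This fallback makes no compound outside the list (F0).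

## Further compounds

F1 | step 6 | tert-butyl 3-(2-hydroxy-3,4,5,6-tetramethoxyphenyl)-3-oxopropanoate | CC(C)(C)OC(=O)CC(=O)c1c(O)c(OC)c(OC)c(OC)c1OC
F2 | step 6 | tert-butyl 2-(2-hydroxy-3,4,5,6-tetramethoxybenzoyl)-3-(4-methoxyphenyl)prop-2-enoate (E/Z mixture) | COc1ccc(C=C(C(=O)OC(C)(C)C)C(=O)c2c(O)c(OC)c(OC)c(OC)c2OC)cc1
F3 | step 6 | tert-butyl (2S)-5,6,7,8-tetramethoxy-2-(4-methoxyphenyl)-4-oxochromane-3-carboxylate (C3 epimers) | COc1ccc([C@@H]2C(C(=O)OC(C)(C)C)C(=O)c3c(OC)c(OC)c(OC)c(OC)c3O2)cc1
F4 | step 3 | 3-acetyl-2-hydroxy-4,5,6-trimethoxybenzaldehyde | CC(=O)c1c(O)c(C=O)c(OC)c(OC)c1OC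
F5 | step 3 | 1-(2,3-dihydroxy-4,5,6-trimethoxyphenyl)ethanone | CC(=O)c1c(O)c(O)c(OC)c(OC)c1OC
F0 | step 5 | none | none
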